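**Plan**
Ring A is the phenol ring, numbered C1 (OH), C2–C5 (Br), C6 (O–aryl); ring B is the 2,4-dibromophenyl group.
Retrosynthesis: the C2–, C3– and C5–Br bonds of ring A go back to C–H and C4–Br to C4–NO2. Then the C3–C4 and C4–C5 bonds are cut, which removes C4 as nitromethane and leaves a 4-pyranone. Last, the O–C bond from the pyranone oxygen to ring B is cut.
Enabling feature: the OH on C1 next to the aryl ether on C6 matches a 4-pyranone carbonyl with an oxygen substituent on its C3, and C4, para to the OH, lies where the pyranone has its ring oxygen. A one-carbon nucleophile bearing a nitro group can therefore be stitched in there and the nitro group later traded for bromine.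
Forward: ring B comes in complete as an aryliodonium salt and is joined to 3-hydroxy-4H-pyran-4-one; the pyranone is then rebuilt into ring A with nitromethane. The OH directs Br to C2, the amine made from the nitro group directs Br to C3 and C5, and a Sandmeyer reaction puts Br on C4.
Stereochemistry: the target has no stereocentre and no stereogenic double bond, so nothing has to be controlled.

Key step: step 3

Assumption: 3-hydroxy-4H-pyran-4-one and 2,4-dibromo-1-iodobenzene are bought.
Remark: C3 and C5 are brominated while C4 still bears NH2, because once C4 carries Br they would be meta to the C1 oxygen and hardly more reactive than the free ortho position of ring B; the phenol is carried as its methyl ether over that stretch because a free 4-aminophenol would be oxidised to a quinone imine by the brominating agent.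

Step 1
Reactants: 1 2,4-dibromo-1-iodobenzene; 2 1,3,5-trimethoxybenzene
Product: 4 (2,4-dibromophenyl)(2,4,6-trimethoxyphenyl)iodonium 4-methylbenzenesulfonate, via hydroxy(tosyloxy)iodoarene 3 (not isolated)
Conditions: mCPBA, TsOH·H2O, MeCN, 77 °C; then 1,3,5-trimethoxybenzene, 77 °C → rt
Reagents that add atoms: p-toluenesulfonic acid, Cc1ccc(cc1)S(=O)(=O)O
Why: One-pot synthesis of an aryl(trimethoxyphenyl)iodonium salt: mCPBA with TsOH oxidises the aryl iodide to the trivalent-iodine species 3, which substitutes the electron-rich trimethoxybenzene by electrophilic aromatic substitution, the aryl bromides being inert to the peracid.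

Step 2
Reactants: 4 (2,4-dibromophenyl)(2,4,6-trimethoxyphenyl)iodonium 4-methylbenzenesulfonate; 5 3-hydroxy-4H-pyran-4-one
Product: 6 3-(2,4-dibromophenoxy)-4H-pyran-4-one
Conditions: K2CO3, MeCN, 60 °C
Reagents that add atoms: none
Why: Metal-free O-arylation of an acidic, phenol-like hydroxyl with a diaryliodonium salt: the pyranolate exchanges onto iodine and ligand coupling transfers the electron-poorer, ortho-substituted dibromophenyl group, while the trimethoxyphenyl group stays on iodine and leaves as its iodide.

Step 3
Reactants: 6 3-(2,4-dibromophenoxy)-4H-pyran-4-one; 7 nitromethane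
Product: 10 2-(2,4-dibromophenoxy)-4-nitrophenol, via nitromethyl dihydropyranone 8 (not isolated), via open-chain nitro dienal 9 (not isolated)
Conditions: MeNO2 (3 equiv), t-BuOK (2.2 equiv), t-BuOH–THF, 25 → 60 °C; then 1 M HCl
Reagents that add atoms: none
Why: The nitronate of nitromethane adds in conjugate fashion to an alpha carbon of the vinylogous ester (drawn for the unhindered C6; attack at C2 ends in the same phenol, since the new carbon is bonded to both alpha carbons in the product), giving 8 as its enolate, a 2H-pyran-4-olate that opens by cleavage of its ring C–O bond (6π electrocyclic or E1cB) to the acyclic enolate aldehyde 9. The nitro-bearing carbon, deprotonated again, attacks the terminal aldehyde in a 6-exo-trig nitro-aldol (Henry) closure, and loss of water with enolisation of the former pyranone carbonyl gives the 4-nitrophenolate, so that C4 of ring A is stitched in with its C3–C4 and C4–C5 bonds. The closest known reaction type is the base-mediated conversion of 2,6-dialkyl-4-pyranones into 3,5-dialkyl-4-nitrophenols, and of pyrylium salts into nitrobenzenes, with nitromethane. No stereocentre is formed and the ring offers no regiochemical choice. The selectivity needed is chemoselectivity against base attack on the alpha-unsubstituted pyranone and against cleavage of the vinylogous aryl ether: nitromethane is kept in excess over t-BuOK so that no free alkoxide is present, and the intramolecular closure followed by irreversible aromatisation should drain the open-chain intermediate before it reacts elsewhere.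

Step 4
Reactants: 10 2-(2,4-dibromophenoxy)-4-nitrophenol
Product: 11 2-bromo-6-(2,4-dibromophenoxy)-4-nitrophenol
Conditions: Br2 (1.05 equiv), NaOAc, AcOH, 25 °C
Reagents that add atoms: bromine, BrBr
Why: Electrophilic aromatic bromination of a 4-nitrophenol ortho to the OH: C2 is the only free ortho or para position of the partly ionised phenol, and the twice-brominated ring B should not react with one equivalent of Br2 at room temperature.

Step 5
Reactants: 11 2-bromo-6-(2,4-dibromophenoxy)-4-nitrophenol
Product: 12 1-bromo-3-(2,4-dibromophenoxy)-2-methoxy-5-nitrobenzene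
Conditions: MeI, K2CO3, DMF, 40 °C
Reagents that add atoms: iodomethane, CI
Why: Williamson ether synthesis on the acidic nitrophenol; the methyl ether keeps the later aminophenol from being oxidised during bromination.

Step 6
Reactants: 12 1-bromo-3-(2,4-dibromophenoxy)-2-methoxy-5-nitrobenzene
Product: 13 3-bromo-5-(2,4-dibromophenoxy)-4-methoxyaniline
Conditions: Fe powder, AcOH, EtOH–H2O, 70 °C
Reagents that add atoms: none
Why: Béchamp-type reduction of the nitro group with Fe in acetic acid, which leaves the aryl bromides and both aryl ethers untouched.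

Step 7
Reactants: 13 3-bromo-5-(2,4-dibromophenoxy)-4-methoxyaniline
Product: 14 2,3,6-tribromo-5-(2,4-dibromophenoxy)-4-methoxyaniline
Conditions: NBS (2.1 equiv), MeCN, 0 → 25 °C
Reagents that add atoms: N-bromosuccinimide, O=C1CCC(=O)N1Br
Why: Electrophilic aromatic bromination ortho to a free amino group: the two open positions of ring A, C3 and C5, both flank the NH2 (its para position is blocked by OMe), so two equivalents of NBS should fill them while the deactivated ring B stays untouched.

Step 8
Reactants: 14 2,3,6-tribromo-5-(2,4-dibromophenoxy)-4-methoxyaniline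
Product: 16 1,2,3,4-tetrabromo-5-(2,4-dibromophenoxy)-6-methoxybenzene, via diazonium hydrogensulfate 15 (not isolated)
Conditions: NaNO2, H2SO4–AcOH, 0–10 °C; then CuBr (cat.), 48% aq. HBr, 70 °C
Reagents that add atoms: hydrogen bromide, Br
Why: Sandmeyer reaction: the weakly basic di-ortho-bromoaniline is diazotised with nitrosylsulfuric acid and CuBr mediates the radical exchange of N2 for Br; the diazonium carbon is meta to the aryloxy group, so no ring closure onto ring B can compete, and HBr as the only halide makes any exchange of the activated ortho bromines degenerate.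

Step 9
Reactants: 16 1,2,3,4-tetrabromo-5-(2,4-dibromophenoxy)-6-methoxybenzene
Product: 18 3,4,5,6-tetrabromo-2-(2,4-dibromophenoxy)phenol, via aryloxydibromoborane 17 (not isolated)
Conditions: BBr3, CH2Cl2, −78 → 25 °C; then H2O
Reagents that add atoms: none
Why: Lewis-acid cleavage of an aryl methyl ether with BBr3: bromide attacks the methyl group of the oxygen–boron adduct in an SN2 step and water frees the phenol from the aryloxyborane, while the diaryl ether and the aryl bromides should not react.

**Compound list**
1 | 2,4-dibromo-1-iodobenzene | Brc1ccc(I)c(Br)c1 | starting material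
2 | 1,3,5-trimethoxybenzene | COc1cc(OC)cc(OC)c1 | starting material
3 | 2,4-dibromo-1-[hydroxy(tosyloxy)iodo]benzene | Cc1ccc(cc1)S(=O)(=O)OI(O)c1ccc(Br)cc1Br | intermediate (not isolated)
4 | (2,4-dibromophenyl)(2,4,6-trimethoxyphenyl)iodonium 4-methylbenzenesulfonate | COc1cc(OC)c([I+]c2ccc(Br)cc2Br)c(OC)c1.Cc1ccc(cc1)S(=O)(=O)[O-] | intermediate
5 | 3-hydroxy-4H-pyran-4-one | O=C1C=COC=C1O | starting material
6 | 3-(2,4-dibromophenoxy)-4H-pyran-4-one | O=C1C=COC=C1Oc1ccc(Br)cc1Br | intermediate
7 | nitromethane | C[N+](=O)[O-] | starting material
8 | 5-(2,4-dibromophenoxy)-2-(nitromethyl)-2,3-dihydro-4H-pyran-4-one (racemic; present as its potassium enolate) | O=C1CC(C[N+](=O)[O-])OC=C1Oc1ccc(Br)cc1Br | intermediate (not isolated)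
9 | (2Z,4Z)-2-(2,4-dibromophenoxy)-3-hydroxy-6-nitrohexa-2,4-dienal (present as its potassium enolate) | O=C/C(Oc1ccc(Br)cc1Br)=C(O)\C=C/C[N+](=O)[O-] | intermediate (not isolated)
10 | 2-(2,4-dibromophenoxy)-4-nitrophenol | Oc1ccc([N+](=O)[O-])cc1Oc1ccc(Br)cc1Br | intermediate
11 | 2-bromo-6-(2,4-dibromophenoxy)-4-nitrophenol | Oc1c(Br)cc([N+](=O)[O-])cc1Oc1ccc(Br)cc1Br | intermediate
12 | 1-bromo-3-(2,4-dibromophenoxy)-2-methoxy-5-nitrobenzene | COc1c(Br)cc([N+](=O)[O-])cc1Oc1ccc(Br)cc1Br | intermediate
13 | 3-bromo-5-(2,4-dibromophenoxy)-4-methoxyaniline | COc1c(Br)cc(N)cc1Oc1ccc(Br)cc1Br | intermediate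
14 | 2,3,6-tribromo-5-(2,4-dibromophenoxy)-4-methoxyaniline | COc1c(Br)c(Br)c(N)c(Br)c1Oc1ccc(Br)cc1Br | intermediate
15 | 2,3,6-tribromo-5-(2,4-dibromophenoxy)-4-methoxybenzenediazonium hydrogensulfate | COc1c(Br)c(Br)c([N+]#N)c(Br)c1Oc1ccc(Br)cc1Br.OS(=O)(=O)[O-] | intermediate (not isolated)
16 | 1,2,3,4-tetrabromo-5-(2,4-dibromophenoxy)-6-methoxybenzene | COc1c(Br)c(Br)c(Br)c(Br)c1Oc1ccc(Br)cc1Br | intermediate
17 | dibromo[3,4,5,6-tetrabromo-2-(2,4-dibromophenoxy)phenoxy]borane | BrB(Br)Oc1c(Br)c(Br)c(Br)c(Br)c1Oc1ccc(Br)cc1Br | intermediate (not isolated)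
18 | 3,4,5,6-tetrabromo-2-(2,4-dibromophenoxy)phenol | Oc1c(Br)c(Br)c(Br)c(Br)c1Oc1ccc(Br)cc1Br | target

Total step count: 9. Longest linear sequence: 9 steps (from 1 to 18).

**Steps most likely to fail**

Step 3 (key step). The alpha-unsubstituted pyranone may be consumed by base-induced ring opening and oligomerisation, or by a second nitronate addition or an intermolecular Henry reaction at the open-chain stage, before the nitro-aldol closure takes place. The fallback gives up the ring rebuild and takes ring A ready-made; it sets out from 4 and comes back to the route at 10. Salt 4 O-arylates commercial 2-methoxy-5-nitrophenol (K2CO3, MeCN, 60 °C) to give 2-(2,4-dibromophenoxy)-1-methoxy-4-nitrobenzene F1, and BBr3 in CH2Cl2 then cleaves the methyl ether and gives 10.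

Step 2. Aryl transfer to the weakly nucleophilic, delocalised pyranolate may be so slow that decomposition of the iodonium salt or transfer of the trimethoxyphenyl group takes over. The fallback builds the pyranone on the finished aryl ether instead. It replaces steps 1 and 2, so it sets out from none of the numbered compounds but from commercial 2,4-dibromophenol and chloroacetone, and it comes back to the route at 6. Alkylation (K2CO3, acetone, reflux) gives 1-(2,4-dibromophenoxy)propan-2-one F2. Heating F2 in excess N,N-dimethylformamide dimethyl acetal condenses both alpha positions and gives (1Z,4E)-2-(2,4-dibromophenoxy)-1,5-bis(dimethylamino)penta-1,4-dien-3-one F3. Aqueous HCl hydrolyses one enaminone end to the enol, which closes onto the other end with loss of dimethylamine and gives 6.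

Step 8. At the carbon flanked by two bromines, bromine transfer to the aryl radical may lose out to hydrogen abstraction or to capture by water, so that reduction or hydroxylation replaces bromination. The fallback puts the C4 bromine in by electrophilic substitution para to the phenol; it sets out from 14 and comes back at 18. Diazotisation as in step 8 gives 15, which H3PO2 reduces to 1,2,5-tribromo-4-(2,4-dibromophenoxy)-3-methoxybenzene F4. BBr3 in CH2Cl2 gives 2,3,5-tribromo-6-(2,4-dibromophenoxy)phenol F5. Br2 (1 equiv) in AcOH at 25 °C then brominates the one free position of ring A, para to the OH, and gives 18.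

**Further compounds**
F1 | step 3 | 2-(2,4-dibromophenoxy)-1-methoxy-4-nitrobenzene | COc1ccc([N+](=O)[O-])cc1Oc1ccc(Br)cc1Br
F2 | step 2 | 1-(2,4-dibromophenoxy)propan-2-one | CC(=O)COc1ccc(Br)cc1Br
F3 | step 2 | (1Z,4E)-2-(2,4-dibromophenoxy)-1,5-bis(dimethylamino)penta-1,4-dien-3-one | CN(C)/C=C/C(=O)/C(Oc1ccc(Br)cc1Br)=C/N(C)C
F4 | step 8 | 1,2,5-tribromo-4-(2,4-dibromophenoxy)-3-methoxybenzene | COc1c(Br)c(Br)cc(Br)c1Oc1ccc(Br)cc1Br
F5 | step 8 | 2,3,5-tribromo-6-(2,4-dibromophenoxy)phenol | Oc1c(Br)c(Br)cc(Br)c1Oc1ccc(Br)cc1Br
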